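## The problem

Compound 28 is a type B polyprenylated acylphloroglucinol built on a bicyclo[3.3.1]nonane-2,4,9-trione. Ring A (C1–C2–C3–C4–C5–C9) is an enolised β-triketone with the 3-hydroxybenzoyl group on C3; ring B (C1–C8–C7–C6–C5–C9) is a cyclohexanone; the rings share C1, C9 and C5. There are four stereocentres: the quaternary bridgeheads C1 and C5 (each with a prenyl group, 3-methylbut-2-enyl), quaternary C8 (methyl and homoprenyl, 4-methylpent-3-enyl) directly bonded to C1, and tertiary C7 (geranyl, equatorial on ring B). Only C7 needs an outside source of chirality. On a monocyclic ring B the C5–C4 bond and the C8–homoprenyl bond must both be made trans to geranyl, and C1 is then fixed by the bridge. Five trisubstituted alkenes rule out strong protic or Lewis acids, halonium reagents, ozone, hydrogenation and unselective oxidants, and the triketone and the phenol have to stay masked until the end. The hardest bond is C1–C2, because C1 is a bridgehead next to quaternary C8. The feature that makes it accessible is that C1 is α to the C9 ketone while C2–C3–C4 is a three-carbon bridge starting at C5. A C9=C1 silyl enol ether and a propynoyl group (C4(=O)–C3≡C2) on C5 therefore place a carbon nucleophile and an alkyne terminus in position for a six-membered closure.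

## Retrosynthesis

**C3–aroyl and unmasking.** 28 is traced to 27, in which the C2 oxygen is a methyl enol ether and the phenol an acetate; both fall to hydroxide in one operation. Cutting the C3–C(O)Ar bond of 27 gives the vinylogous ester 24 and 3-acetoxybenzoyl chloride 26 (from acid 25). Putting the aroyl group on last keeps the most electrophilic carbonyl out of all the organometallic steps. The forward reaction is a vinylic C3 lithiation and C-acylation.

**C1–prenyl.** Cutting the bridgehead C1–CH2 bond of 24 gives 23 and prenyl bromide 10. The alternative, carrying the C1 prenyl group through the ring closure, would require the key step to form two adjacent quaternary carbons (C1 and C8). The forward reaction is a bridgehead lithiation α to C9 and an alkylation, which can only occur with retention.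

**C2 oxygen.** 23 is traced through the trione 22 and the C2 alcohol 21 to the enone 19 (C2=C3–C4=O). These are functional-group changes only: conjugate borylation/oxidation, alcohol oxidation and enol ether formation. The forward sequence must give the C2 (not C4) methyl enol ether, which is the less hindered one because C2 sits next to the C1 methine and C4 next to quaternary C5.

**C1–C2 (key step).** Cutting C1–C2 of 19 opens ring A and gives the monocyclic silyl enol ether ynone 18. Against the neighbouring cut C4–C5, this one keeps quaternary C5 as the anchor of the tether and forms the hindered bridgehead bond intramolecularly, without strong base. Against a C1–C8 cut it leaves all ring B stereochemistry to be set on a simple cyclohexenone. 18 has one ring and three stereocentres (C5, C7, C8). The forward reaction must be a 6-endo-dig attack of C1 on C2 through carbon, not oxygen.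

**Adjusting 18.** 18 comes from the propargylic alcohol 17 by oxidation, and 17 from the tris-silyl compound 16 by methanolysis of the O–SiMe3 and C–SiMe3 groups. The alkyne is unmasked at the alcohol stage because a silyl ynone would take up methoxide under the same conditions.

**C8–homoprenyl.** Cutting the C8–CH2 bond of 16 gives enone 13 and the Grignard reagent 15 (from bromide 14). The conjugate addition creates quaternary C8 and delivers the C9=C1 enolate regiospecifically, which is trapped on oxygen. Once C5 is quaternary no other enol ether of C9 is possible. The forward reaction must add trans to the C7 geranyl group.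

**C5 quaternary centre.** Cutting C5–C4 of 13 gives enone 11 and 3-(trimethylsilyl)propynal 12; cutting C5–CH2 of 11 gives enone 9 and prenyl bromide 10. On the enone, C5 is the only kinetically enolisable position, so both bonds are regiochemically unambiguous; on the saturated ketone they would not be. Prenyl goes in first so that the aldehyde, arriving second, takes the face opposite to geranyl.

**Ring B and C7.** 9 comes from enone 7 by conjugate methylation and re-oxidation (C8–CH3). 7 is cut at C6–C7 and C1=C8 into aldehyde 4 and methyl vinyl ketone 5, through keto aldehyde 6. An enamine-catalysed Michael addition sets C7 absolutely; this is preferred to an auxiliary-controlled alkylation of a vinylogous ester because it is catalytic and the geranyl chain enters intact. 4 comes from nitrile 3, made from geranyl bromide 1 and acetonitrile 2.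

## Roads not taken

**Alternative 1: epoxide-opening cyclisation of a bis(enol ether).** The cut is C1–C8. The precursor A1 is a 2,6-dimethoxycyclohexa-1,4-diene whose quaternary carbon carries prenyl and a 2,3-epoxygeranyl chain. With Me3SiOTf, one of its two enol ethers would attack C8 of the epoxide with inversion and close ring B to give A2 (C9 ketone, C4 methyl enol ether, C1–H, equatorial C7–OH).
- Merits: C8 is set stereospecifically from an enantioenriched epoxide, C1 and C5 are set in the same event, and the enol ether regiochemistry is defined. In C8 control this road is better than the chosen one, which relies on the facial selectivity of a cuprate.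
- Weak points for 28: A2 has a hydroxyl where 28 has the geranyl group. A ten-carbon E-allylic chain would have to replace a C–O bond at a hindered secondary carbon next to quaternary C8, and the E-trisubstituted alkene would have to be built late. C2 would still need allylic oxidation, and a silyl triflate must be tolerated by the side-chain alkenes.
- Comparison: the chosen plan brings geranyl in unchanged in step 1 and derives C5, C8 and C1 from C7.

**Alternative 2: diazo insertion into a bicyclo[3.2.1]octanetrione.** The cuts are C2–C3 and C3–C4. The α-diketone bridge of A3 (C2 and C4 directly bonded, both bridgeheads already prenylated) would be expanded by the aroyldiazomethane A4 under BF3·OEt2 or Sc(OTf)3: addition to C4, 1,2-shift of acyl carbon C2 and loss of N2 would give the silyl ether A5 of 28.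
- Merits: the most convergent endgame, with no bridgehead lithiation and no enol ether protection; C3 and the aroyl group arrive together. In late-stage step count it is better than the chosen plan.
- Weak points: the difficulty moves into A3, which needs both quaternary bridgeheads, C7, C8 and a vicinal tricarbonyl, with no obvious short route. An acceptor-substituted diazo compound is a weak nucleophile towards a ketone flanked by a quaternary carbon. Migration of the bridgehead carbon instead of the acyl carbon, or attack at C9, would give other skeletons. The Lewis acid meets five electron-rich alkenes.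
- Comparison: the chosen plan closes ring A by a reaction type already known to give this ring system and keeps the stereochemical problem on a monocyclic ring.

**Alternative 3: diketene annulation and oxidative ring expansion.** The cuts are C4–C5 and C1–C9. The lithium enolate of cyclopentanone A6 would be acylated at C5 by diketene, and the released methyl ketone enolate would add to C9, giving the cis-fused hydrindane A7 with a C9 carbinol. A later oxidative 1,2-shift of C8 from C9 to C1 would produce the bicyclo[3.3.1] skeleton.
- Merits: ring A arrives with both C2 and C4 oxygens in one step from a cheap reagent, and the sequence is shorter on paper than the chosen one, which needs three steps to oxidise C2.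
- Weak points: the skeleton is only reached through a rearrangement under oxidising conditions, in the presence of five trisubstituted alkenes and electron-rich enols, and the shift must select C8. The C5 configuration relative to C7 and the cis ring fusion must both emerge from the annulation on a five-membered ring. C1 prenylation and C3 aroylation are still needed afterwards, so the endgame is no shorter.
- Comparison: the chosen plan holds ring B at its final size throughout, so the C5, C7 and C8 relationships rest on cyclohexenone facial arguments, and it needs no skeletal rearrangement.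

Key step: step 10

Convention: C1–C9 refer to the skeleton of 28 in every compound; prenyl = 3-methylbut-2-en-1-yl, homoprenyl = 4-methylpent-3-en-1-yl, geranyl = (2E)-3,7-dimethylocta-2,6-dien-1-yl.

Assumption: 28 is taken as the C4-enol drawn in its SMILES, one of the equilibrating enol forms of the 3-acyl-2,4-dione.

## Route

Step 1
Reactants: 1 geranyl bromide; 2 acetonitrile
Product: 3 (4E)-5,9-dimethyldeca-4,8-dienenitrile
Conditions: MeCN (3 equiv), LiN(i-Pr)2, THF, −78 °C; then 1, −78 → 0 °C
Reagents that add atoms: none
Why: SN2 alkylation of lithiated acetonitrile by the primary allylic bromide; excess nucleophile suppresses double alkylation and the E alkene is not touched.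

Step 2
Reactants: 3 (4E)-5,9-dimethyldeca-4,8-dienenitrile
Product: 4 (4E)-5,9-dimethyldeca-4,8-dienal
Conditions: i-Bu2AlH, CH2Cl2, −78 °C; then 1 M HCl, 0 °C
Reagents that add atoms: water, O
Why: Partial hydride reduction of the nitrile stops at the N-aluminio imine, which is hydrolysed to the aldehyde on work-up.

Step 3
Reactants: 4 (4E)-5,9-dimethyldeca-4,8-dienal; 5 methyl vinyl ketone
Product: 7 (4S)-4-geranylcyclohex-2-en-1-one, via keto aldehyde 6 (not isolated)
Conditions: (S)-2-[methoxy(diphenyl)methyl]pyrrolidine (5 mol%), ethyl 3,4-dihydroxybenzoate (20 mol%), neat, 4 °C; volatiles removed; then LiOH, i-PrOH, 23 °C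
Reagents that add atoms: none
Why: Enamine-catalysed Michael addition of the aldehyde to the vinyl ketone forms C6–C7; the diphenylmethoxymethyl group of the (S)-catalyst shields one face of the E-enamine, so the bond forms on the other face and the (S)-aldehyde 6 results. LiOH then closes ring B by intramolecular aldol condensation (C1=C8), after which the stereocentre is no longer α to a carbonyl.

Step 4
Reactants: 7 (4S)-4-geranylcyclohex-2-en-1-one
Product: 9 (4S)-4-geranyl-3-methylcyclohex-2-en-1-one, via trimethylsilyl enol ether 8 (not isolated)
Conditions: MeMgBr, CuBr·SMe2 (5 mol%), Me3SiCl, HMPA, THF, −78 °C; then Pd(OAc)2, MeCN, 23 °C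
Reagents that add atoms: methylmagnesium bromide, C[Mg]Br; chlorotrimethylsilane, C[Si](C)(C)Cl (silyl group of 8 only)
Why: Copper-catalysed, silyl chloride-accelerated conjugate addition gives the regiodefined enol silane, and Saegusa–Ito oxidation restores the C1=C8 alkene; the transient C8 centre is erased and C7 is untouched.

Step 5
Reactants: 9 (4S)-4-geranyl-3-methylcyclohex-2-en-1-one; 10 prenyl bromide
Product: 11 (4R)-4-geranyl-3-methyl-6-prenylcyclohex-2-en-1-one (both epimers at C5 of the target numbering)
Conditions: LiN(i-Pr)2, THF, −78 °C; then 10, −78 → 0 °C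
Reagents that add atoms: none
Why: Kinetic α′-deprotonation of the enone to the cross-conjugated dienolate and SN2 alkylation (Stork–Danheiser-type α′ alkylation); the C5 configuration does not matter because C5 is enolised again in step 6.

Step 6
Reactants: 11 (4R)-4-geranyl-3-methyl-6-prenylcyclohex-2-en-1-one; 12 3-(trimethylsilyl)propynal
Product: 13 enone with quaternary C5 bearing prenyl and CH(OSiMe3)C≡CSiMe3 (side chain trans to geranyl; both carbinol epimers)
Conditions: LiN(i-Pr)2, THF, −78 → −40 °C; then 12, −78 °C; then Me3SiCl, −78 → 0 °C
Reagents that add atoms: chlorotrimethylsilane, C[Si](C)(C)Cl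
Why: Aldol addition of the fully substituted C5 lithium enolate creates the quaternary centre; the aldehyde should approach the dienolate face opposite the C7 geranyl group (held pseudoaxial by A(1,2) strain with the C8 methyl), so C5–C4 forms trans to geranyl. Silylating the aldolate in the flask blocks retro-aldol cleavage.

Step 7
Reactants: 13 C5-quaternary enone; 14 5-bromo-2-methylpent-2-ene
Product: 16 tert-butyldimethylsilyl enol ether (C9=C1) with quaternary C8, via Grignard reagent 15 (not isolated)
Conditions: 14, Mg, THF, 23 °C; CuBr·SMe2 (0.5 equiv per Grignard), THF, −78 °C; then 13, −78 → −30 °C; then t-BuMe2SiOTf, −78 → 0 °C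
Reagents that add atoms: tert-butyldimethylsilyl trifluoromethanesulfonate, CC(C)(C)[Si](C)(C)OS(=O)(=O)C(F)(F)F
Why: Organocuprate conjugate addition to the β,β-disubstituted enone forms quaternary C8; the nucleophile is expected to enter anti to the neighbouring C7 geranyl group, giving homoprenyl trans and methyl cis to geranyl. O-silylation of the resulting enolate fixes the C9=C1 enol ether regiospecifically.

Step 8
Reactants: 16 tris-silyl compound
Product: 17 propargylic alcohol with terminal alkyne and intact tert-butyldimethylsilyl enol ether
Conditions: K2CO3, MeOH, 0 °C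
Reagents that add atoms: none
Why: Carbonate-mediated methanolysis cleaves the O–SiMe3 and alkynyl C–SiMe3 bonds; the bulkier silyl enol ether, flanked by two quaternary carbons, should survive, and with no free ketone present retro-aldol cleavage is not possible.

Step 9
Reactants: 17 propargylic alcohol
Product: 18 silyl enol ether ynone (C5 propynoyl; C9=C1 enol ether)
Conditions: Dess–Martin periodinane, NaHCO3, CH2Cl2, 0 → 23 °C
Reagents that add atoms: none
Why: Buffered Dess–Martin oxidation of the secondary propargylic alcohol gives the ynone without acid that would hydrolyse the enol ether.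

Step 10
Reactants: 18 silyl enol ether ynone
Product: 19 5-prenyl-7-geranyl-8-methyl-8-homoprenylbicyclo[3.3.1]non-2-ene-4,9-dione (C1–H)
Conditions: Ph3PAuNTf2 (5 mol%), acetone containing H2O (1 equiv), 23 °C
Reagents that add atoms: none
Why: Ph3PAuNTf2 (monovalent gold) binds the alkyne of the ynone and the enol ether carbon C1 attacks the terminal carbon C2 anti to gold; the silyloxocarbenium ion at C9 loses silicon to water and the α-aurated enone is protodeaurated to the C2=C3 enone. The closest known reaction type is the gold-catalysed carbocyclisation of cyclic silyl enol ethers onto tethered alkynes (a Conia-ene-type process), which gives bicyclo[3.3.1]nonenones. Ring A (C1–C2–C3–C4–C5–C9) closes in the 6-endo-dig mode. The only new stereocentre, C1, is set by the tether: the propynoyl group on quaternary C5 can reach C1 only across the face of ring B on which it stands, so C1–C2 forms cis to C5–C4 and the C1 hydrogen ends up exo. The step needs 6-endo over 5-exo closure and carbon over oxygen attack; the Michael polarity of the ynone makes C2 the electrophilic terminus, the 5-exo product would be a more strained bicyclo[3.2.1]octane with an exocyclic alkene, and silicon on oxygen keeps the nucleophile carbon-centred. The enol ether must also react faster than the C5 prenyl alkene as π-nucleophile, which its higher nucleophilicity and the six-membered transition state should ensure. Ring B can hold the acyl group axial because its only 1,3-diaxial partner is the C7 hydrogen, geranyl being on the other face.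

Step 11
Reactants: 19 bicyclic enedione
Product: 21 C2 alcohol (2-hydroxybicyclo[3.3.1]nonane-4,9-dione; C2 epimers), via C2 pinacol boronate 20 (not isolated)
Conditions: B2pin2, CuCl (10 mol%), NaOt-Bu (10 mol%), DPEphos (10 mol%), MeOH (2 equiv), THF, 23 °C; then NaBO3·4H2O, THF/H2O, 23 °C
Reagents that add atoms: bis(pinacolato)diboron, CC1(C)OB(OC1(C)C)B1OC(C)(C)C(C)(C)O1 (boron of 20 only); sodium perborate, [Na+].[O-]OB=O (oxygen at C2)
Why: Copper-catalysed conjugate borylation puts boron on the β-carbon C2 of the enone, and perborate oxidation turns C–B into C–OH with retention; the C2 configuration is not controlled and is removed in step 12.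

Step 12
Reactants: 21 C2 alcohol
Product: 22 bicyclo[3.3.1]nonane-2,4,9-trione (C1–H; enolised through C3)
Conditions: Dess–Martin periodinane, NaHCO3, CH2Cl2, 0 → 23 °C
Reagents that add atoms: none
Why: Dess–Martin oxidation of the β-hydroxy ketone to the β-diketone; C1 is a bridgehead and does not enolise.

Step 13
Reactants: 22 trione
Product: 23 2-methoxybicyclo[3.3.1]non-2-ene-4,9-dione (C1–H)
Conditions: HC(OMe)3, p-TsOH·H2O (cat.), MeOH, 23 → 40 °C
Reagents that add atoms: trimethyl orthoformate, COC(OC)OC
Why: Acid-catalysed enol ether formation with orthoformate as water scavenger; methanol should add to the less hindered C2 carbonyl (next to the C1 methine) rather than C4 (next to quaternary C5), as in the closely related 8,8-dimethyl triones of this class.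

Step 14
Reactants: 23 2-methoxy enone; 10 prenyl bromide
Product: 24 C1-prenylated 2-methoxy enone
Conditions: LiN(i-Pr)2, THF, −78 °C; then 10, −78 → 23 °C
Reagents that add atoms: none
Why: Bridgehead lithiation α to the C9 ketone and SN2 alkylation, the established way to substitute bicyclo[3.3.1]nonane-2,4,9-trione methyl enol ethers; substitution at a bridgehead can only occur with retention, so C1 is fixed by the ring system.

Step 15
Reactants: 25 3-acetoxybenzoic acid
Product: 26 3-acetoxybenzoyl chloride
Conditions: (COCl)2, DMF (cat.), CH2Cl2, 0 → 23 °C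
Reagents that add atoms: oxalyl chloride, ClC(=O)C(Cl)=O
Why: Vilsmeier-type conversion of the acid into the acid chloride; the aryl acetate is inert.

Step 16
Reactants: 24 C1-prenylated 2-methoxy enone; 26 3-acetoxybenzoyl chloride
Product: 27 3-(3-acetoxybenzoyl)-2-methoxy enone
Conditions: lithium 2,2,6,6-tetramethylpiperidide, THF, −78 °C; then 26, −78 → 0 °C
Reagents that add atoms: none
Why: With both bridgeheads substituted, the hindered amide removes the vinylic C3–H of the vinylogous ester (α-lithiation of a β-alkoxy enone) and the vinyllithium is C-acylated by the acid chloride; any acetate lost or phenol re-acylated here converges in step 17.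

Step 17
Reactants: 27 protected target
Product: 28 target, CNP0285073.1
Conditions: LiOH, 1,4-dioxane/H2O, 90 °C
Reagents that add atoms: lithium hydroxide, [Li+].[OH-] (oxygen at C2)
Why: Hydroxide cleaves the vinylogous methyl ester by conjugate addition–elimination at C2 and saponifies the aryl acetate, releasing the β-triketone and the phenol together; no stereocentre is enolisable.

## Compound list

1 | geranyl bromide, (2E)-1-bromo-3,7-dimethylocta-2,6-diene | CC(C)=CCC/C(C)=C/CBr | starting material
2 | acetonitrile | CC#N | starting material
3 | (4E)-5,9-dimethyldeca-4,8-dienenitrile | CC(C)=CCC/C(C)=C/CCC#N | intermediate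
4 | (4E)-5,9-dimethyldeca-4,8-dienal | CC(C)=CCC/C(C)=C/CCC=O | intermediate
5 | methyl vinyl ketone (but-3-en-2-one) | CC(=O)C=C | starting material
6 | (2S)-2-geranyl-5-oxohexanal | CC(C)=CCC/C(C)=C/C[C@@H](C=O)CCC(C)=O | intermediate (not isolated)
7 | (4S)-4-geranylcyclohex-2-en-1-one | CC(C)=CCC/C(C)=C/C[C@@H]1CCC(=O)C=C1 | intermediate
8 | trimethylsilyl enol ether of trans-4-geranyl-3-methylcyclohexanone, (3S,4S) | CC(C)=CCC/C(C)=C/C[C@@H]1CCC(O[Si](C)(C)C)=C[C@H]1C | intermediate (not isolated)
9 | (4S)-4-geranyl-3-methylcyclohex-2-en-1-one | CC(C)=CCC/C(C)=C/C[C@@H]1CCC(=O)C=C1C | intermediate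
10 | prenyl bromide, 1-bromo-3-methylbut-2-ene | CC(C)=CCBr | starting material
11 | (4R)-4-geranyl-3-methyl-6-prenylcyclohex-2-en-1-one, both C6 epimers | CC(C)=CCC/C(C)=C/C[C@@H]1CC(CC=C(C)C)C(=O)C=C1C | intermediate
12 | 3-(trimethylsilyl)propynal | C[Si](C)(C)C#CC=O | starting material
13 | (4R)-4-geranyl-3-methyl-6-prenyl-6-[1-(trimethylsilyloxy)-3-(trimethylsilyl)prop-2-ynyl]cyclohex-2-en-1-one, side chain trans to geranyl, both carbinol epimers | CC(C)=CCC/C(C)=C/C[C@@H]1C[C@@](CC=C(C)C)(C(O[Si](C)(C)C)C#C[Si](C)(C)C)C(=O)C=C1C | intermediate
14 | 5-bromo-2-methylpent-2-ene | CC(C)=CCCBr | starting material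
15 | (4-methylpent-3-enyl)magnesium bromide | CC(C)=CCC[Mg]Br | intermediate (not isolated)
16 | C9=C1 tert-butyldimethylsilyl enol ether; C5 prenyl and CH(OSiMe3)C≡CSiMe3 (trans to geranyl); C8 methyl cis and homoprenyl trans to geranyl | CC(C)=CCC/C(C)=C/C[C@@H]1C[C@@](CC=C(C)C)(C(O[Si](C)(C)C)C#C[Si](C)(C)C)C(O[Si](C)(C)C(C)(C)C)=C[C@@]1(C)CCC=C(C)C | intermediate
17 | as 16 with CH(OH)C≡CH on C5 | CC(C)=CCC/C(C)=C/C[C@@H]1C[C@@](CC=C(C)C)(C(O)C#C)C(O[Si](C)(C)C(C)(C)C)=C[C@@]1(C)CCC=C(C)C | intermediate
18 | as 16 with propynoyl C(=O)C≡CH on C5 (key-step precursor) | CC(C)=CCC/C(C)=C/C[C@@H]1C[C@@](CC=C(C)C)(C(=O)C#C)C(O[Si](C)(C)C(C)(C)C)=C[C@@]1(C)CCC=C(C)C | intermediate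
19 | 5-prenyl-7-geranyl-8-methyl-8-homoprenylbicyclo[3.3.1]non-2-ene-4,9-dione, C1–H exo, geranyl equatorial on ring B, C8 methyl cis to geranyl | CC(C)=CCC/C(C)=C/C[C@@H]1C[C@]2(CC=C(C)C)C(=O)[C@@H](C=CC2=O)[C@@]1(C)CCC=C(C)C | intermediate
20 | C2 pinacol boronate of the 4,9-dione, C2 epimers | CC(C)=CCC/C(C)=C/C[C@@H]1C[C@]2(CC=C(C)C)C(=O)[C@@H](C(B3OC(C)(C)C(C)(C)O3)CC2=O)[C@@]1(C)CCC=C(C)C | intermediate (not isolated)
21 | 2-hydroxy-4,9-dione, C2 epimers | CC(C)=CCC/C(C)=C/C[C@@H]1C[C@]2(CC=C(C)C)C(=O)[C@@H](C(O)CC2=O)[C@@]1(C)CCC=C(C)C | intermediate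
22 | bicyclo[3.3.1]nonane-2,4,9-trione with C1–H (drawn as triketone) | CC(C)=CCC/C(C)=C/C[C@@H]1C[C@]2(CC=C(C)C)C(=O)[C@@H](C(=O)CC2=O)[C@@]1(C)CCC=C(C)C | intermediate
23 | 2-methoxybicyclo[3.3.1]non-2-ene-4,9-dione with C1–H | CC(C)=CCC/C(C)=C/C[C@@H]1C[C@]2(CC=C(C)C)C(=O)[C@@H](C(OC)=CC2=O)[C@@]1(C)CCC=C(C)C | intermediate
24 | 1,5-diprenyl-2-methoxybicyclo[3.3.1]non-2-ene-4,9-dione | CC(C)=CCC/C(C)=C/C[C@@H]1C[C@]2(CC=C(C)C)C(=O)[C@@](CC=C(C)C)(C(OC)=CC2=O)[C@@]1(C)CCC=C(C)C | intermediate
25 | 3-acetoxybenzoic acid | CC(=O)Oc1cccc(c1)C(O)=O | starting material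
26 | 3-acetoxybenzoyl chloride | CC(=O)Oc1cccc(c1)C(Cl)=O | intermediate
27 | 3-(3-acetoxybenzoyl)-1,5-diprenyl-2-methoxybicyclo[3.3.1]non-2-ene-4,9-dione | CC(C)=CCC/C(C)=C/C[C@@H]1C[C@]2(CC=C(C)C)C(=O)[C@@](CC=C(C)C)(C(OC)=C(C(=O)c3cccc(OC(C)=O)c3)C2=O)[C@@]1(C)CCC=C(C)C | intermediate
28 | CNP0285073.1, 3-(3-hydroxybenzoyl)-4-hydroxy-1,5-diprenyl-7-geranyl-8-methyl-8-homoprenylbicyclo[3.3.1]non-3-ene-2,9-dione | CC(C)=CCC/C(C)=C/C[C@@H]1C[C@]2(CC=C(C)C)C(=O)[C@@](CC=C(C)C)(C(=O)C(C(=O)c3cccc(O)c3)=C2O)[C@@]1(C)CCC=C(C)C | target

## Step count and risks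

Total: 17 steps. Longest linear sequence: 16 steps (steps 1–14, 16 and 17, from 1 to 28); step 15 is a one-step branch.

**Step 10 (key step).** The most likely failure is loss of silicon from the enol ether before the C–C bond forms. That would give the free diketone, which can close through oxygen. Gold may also engage the C5 prenyl alkene in an enyne cycloisomerisation. The fallback leaves the ynone and uses the non-conjugated alkyne. It sets out from 17 and returns at 19. The alcohol of 17 is silylated (t-BuMe2SiOTf, 2,6-lutidine) to the propargylic silyl ether F1. [(JohnPhos)Au(NCMe)]SbF6 in acetone then closes ring A by the same attack of C1 on C2 to give the bicyclic allylic silyl ether F2. Bu4NF releases the C4 alcohol F3, and Dess–Martin oxidation gives 19.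

**Step 7.** Quaternary C5 may bias the ring conformation so that the cuprate adds to C8 with poor facial selectivity, or even cis to geranyl, which would give the wrong C8 epimer. The fallback exchanges the roles of the two C8 substituents, so that a nucleophile entering cis to geranyl delivers the correct centre. It sets out from 7 and returns at 16. Grignard reagent 15 is added to 7 under the conditions of step 4 to give the trans enol silane F4, and Pd(OAc)2 gives the 3-homoprenyl enone F5. Prenylation as in step 5 gives F6, and aldol addition with silylation as in step 6 gives the C5-quaternary enone F7. MeMgBr/CuBr·SMe2 followed by t-BuMe2SiOTf then gives 16.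

**Step 13.** Enol ether formation may lack regioselectivity and produce the 4-methoxy isomer, or the acid may add methanol to side-chain alkenes. The fallback fixes the oxygen–methyl bond before the double bond exists. It sets out from 21 and returns at 23. The C2 alcohol is methylated (MeOTf, 2,6-di-tert-butyl-4-methylpyridine) to the β-methoxy ketone F8. Enolisation towards C3, the only enolisable position of C4 (LiN(SiMe3)2, Me3SiCl), gives the enol silane F9, and Saegusa–Ito oxidation with Pd(OAc)2 gives 23.

**Step 14.** The bridgehead anion next to quaternary C8 may react slowly with the bulky allylic bromide or attack it in the SN2′ sense; lithiation at C3 may compete. The fallback uses a smaller electrophile and builds the prenyl terminus by metathesis. It sets out from 23 and returns at 24. Bridgehead lithiation and allyl bromide give the C1-allyl compound F10, and cross-metathesis with 2-methylbut-2-ene (second-generation Grubbs catalyst) gives 24. The trisubstituted alkenes already present should react much more slowly than the terminal allyl group.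

## Further compounds

F1 | step 10 | propargylic tert-butyldimethylsilyl ether of 17 | CC(C)=CCC/C(C)=C/C[C@@H]1C[C@@](CC=C(C)C)(C(O[Si](C)(C)C(C)(C)C)C#C)C(O[Si](C)(C)C(C)(C)C)=C[C@@]1(C)CCC=C(C)C
F2 | step 10 | 4-(tert-butyldimethylsilyloxy)bicyclo[3.3.1]non-2-en-9-one, C4 epimers | CC(C)=CCC/C(C)=C/C[C@@H]1C[C@]2(CC=C(C)C)C(=O)[C@@H](C=CC2O[Si](C)(C)C(C)(C)C)[C@@]1(C)CCC=C(C)C
F3 | step 10 | 4-hydroxybicyclo[3.3.1]non-2-en-9-one, C4 epimers | CC(C)=CCC/C(C)=C/C[C@@H]1C[C@]2(CC=C(C)C)C(=O)[C@@H](C=CC2O)[C@@]1(C)CCC=C(C)C
F4 | step 7 | trimethylsilyl enol ether of trans-4-geranyl-3-homoprenylcyclohexanone | CC(C)=CCC/C(C)=C/C[C@@H]1CCC(O[Si](C)(C)C)=C[C@H]1CCC=C(C)C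
F5 | step 7 | (4S)-4-geranyl-3-homoprenylcyclohex-2-en-1-one | CC(C)=CCC/C(C)=C/C[C@@H]1CCC(=O)C=C1CCC=C(C)C
F6 | step 7 | (4R)-4-geranyl-3-homoprenyl-6-prenylcyclohex-2-en-1-one, C6 epimers | CC(C)=CCC/C(C)=C/C[C@@H]1CC(CC=C(C)C)C(=O)C=C1CCC=C(C)C
F7 | step 7 | 3-homoprenyl analogue of 13 | CC(C)=CCC/C(C)=C/C[C@@H]1C[C@@](CC=C(C)C)(C(O[Si](C)(C)C)C#C[Si](C)(C)C)C(=O)C=C1CCC=C(C)C
F8 | step 13 | 2-methoxybicyclo[3.3.1]nonane-4,9-dione, C2 epimers | CC(C)=CCC/C(C)=C/C[C@@H]1C[C@]2(CC=C(C)C)C(=O)[C@@H](C(OC)CC2=O)[C@@]1(C)CCC=C(C)C
F9 | step 13 | 2-methoxy-4-(trimethylsilyloxy)bicyclo[3.3.1]non-3-en-9-one | CC(C)=CCC/C(C)=C/C[C@@H]1C[C@]2(CC=C(C)C)C(=O)[C@@H](C(OC)C=C2O[Si](C)(C)C)[C@@]1(C)CCC=C(C)C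
F10 | step 14 | 1-allyl-5-prenyl-2-methoxybicyclo[3.3.1]non-2-ene-4,9-dione | CC(C)=CCC/C(C)=C/C[C@@H]1C[C@]2(CC=C(C)C)C(=O)[C@@](CC=C)(C(OC)=CC2=O)[C@@]1(C)CCC=C(C)C
A1 | alternative 1 | 2,6-dimethoxy-1-prenyl-1-(2,3-epoxygeranyl)cyclohexa-2,5-diene | COC1=CCC=C(OC)C1(CC=C(C)C)C[C@H]2O[C@]2(C)CCC=C(C)C
A2 | alternative 1 | bicyclic C9 ketone with C4 methyl enol ether, C1–H and equatorial C7 hydroxyl | O[C@@H]1C[C@]2(CC=C(C)C)C(=O)[C@@H](CC=C2OC)[C@@]1(C)CCC=C(C)C
A3 | alternative 2 | bicyclo[3.2.1]octane trione with C2–C4 α-diketone bridge and both bridgehead prenyl groups | CC(C)=CCC/C(C)=C/C[C@@H]1C[C@]2(CC=C(C)C)C(=O)[C@@](CC=C(C)C)(C(=O)C2=O)[C@@]1(C)CCC=C(C)C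
A4 | alternative 2 | 2-diazo-1-[3-(tert-butyldimethylsilyloxy)phenyl]ethanone | [N-]=[N+]=CC(=O)c1cccc(O[Si](C)(C)C(C)(C)C)c1
A5 | alternative 2 | tert-butyldimethylsilyl ether of 28 | CC(C)=CCC/C(C)=C/C[C@@H]1C[C@]2(CC=C(C)C)C(=O)[C@@](CC=C(C)C)(C(=O)C(C(=O)c3cccc(O[Si](C)(C)C(C)(C)C)c3)=C2O)[C@@]1(C)CCC=C(C)C
A6 | alternative 3 | 4-geranyl-3-methyl-3-homoprenyl-2-prenylcyclopentanone | CC(C)=CCC/C(C)=C/C[C@@H]1CC(CC=C(C)C)C(=O)[C@@]1(C)CCC=C(C)C
A7 | alternative 3 | cis-fused hydrindane hydroxy diketone (C9 carbinol) | CC(C)=CCC/C(C)=C/C[C@@H]1C[C@@]2(CC=C(C)C)C(=O)CC(=O)C[C@@]2(O)[C@@]1(C)CCC=C(C)C
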